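(The readings stem from a simulated flask with made-up constants; the scatter is artificial.)

The target is one of two exits for the starting material. The other is the quenched substrate, and a further step turns target into its isomer.

in all of them: gas phase 200 mM (held); catalyst 71 mM

|  | starting material | protic impurity | remark | time |
|---|---|---|---|---|
| amber | 1.4 M | 0.70 M | run made earlier |  |
| green | 1.4 M | 2.8 M | run made earlier |  |
| teal | 0.70 M | 1.4 M | run made earlier |  |
| Wednesday's | 1.4 M | 1.40 M |  | 2.5 d |
| Sunday's | 1.4 M | 1.40 M |  | 5.0 d |

| run | time / h | target / % |
|---|---|---|
| amber | 8.00 | 11.8 |
| amber | 15.0 | 20.6 |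
| amber | 20.0 | 25.0 |
| amber | 30.0 | 34.3 |
| amber | 40.0 | 41.6 |
| green | 3.00 | 3.7 |
| green | 5.00 | 6.7 |
| green | 10.0 | 13.7 |
| green | 20.0 | 22.3 |
| green | 40.0 | 33.4 |
| teal | 3.00 | 4.8 |
| teal | 5.00 | 7.9 |
| teal | 10.0 | 15.2 |
| teal | 20.0 | 23.9 |
| teal | 40.0 | 38.4 |

(scatter of a reading: 0.5 percentage points)

- at the start none of the gas is dissolved
- steps under discussion: starting material + protic impurity -> quenched substrate; target <-> isomer of the product; gas phase <-> dissolved gas; starting material + dissolved gas + catalyst -> catalyst + target

* which of the two there is more of at the end, Wednesday's (isomer of the product / target)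
* which of the two there is more of at the end, Sunday's (isomer of the product / target)
* target at the end, in percent of the starting material charged, Wednesday's
* target at the end, in percent of the starting material charged, Sunday's

What can a single curve tell you? With the gas held and the catalyst unchanged, I expect starting material to leave pseudo-first-order, with a loss constant that adds formation and quench. Target then climbs towards a ceiling, and the gain over a second equal interval, divided by the gain over the first, is the exponential of minus that constant times the interval. Over 20.0 h intervals this gives 0.0205 h⁻¹ for amber, 0.0349 h⁻¹ for green and 0.0250 h⁻¹ for teal.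

Which part is quench? Green's constant exceeds amber's, and scaling that difference by [protic impurity] gives 0.00961 h⁻¹ at 1.40 M. Teal was charged at that level, so formation is 0.0154 h⁻¹.

And the weak spot? Wednesday's flask has equal charges, so its impurity falls further. My first round, with teal's constant, has quench taking 29.9 % of the charge by the end. Putting that back, the average [protic impurity] is 85.0 % of its charge. This gives the corrected loss constant 0.0236 h⁻¹.

So what do you commit to? Target plus isomer: 49.4 % for Wednesday's flask and, keeping the same constant as a rough step, 61.4 % for Sunday's. These readings give that split poorly and stop at 40.0 h, before either end, so what follows is judgement and not a bound. Teal's target stood at 38.4 % there, which is 77.7 % of my sum for Wednesday's flask, so I take target as the larger in Wednesday's flask and, less safely, in Sunday's.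

The forecast, which unlike my sum counts target by itself, gives 45 % for Wednesday's flask and 51 % for Sunday's, and says “Target should therefore stay dominant in both runs”.

The simulation gives 46.5 % target against 4.94 % isomer in Wednesday's flask, and 52.4 % against 12.4 % in Sunday's.

    starting material + protic impurity → quenched substrate (k = 1.00 × 10⁻⁴ M⁻¹ min⁻¹)
    target ⇌ isomer of the product (K = 0.910, k = 5.00 × 10⁻⁵ min⁻¹)
    gas phase ⇌ dissolved gas, rate k3*(csat - [dissolved gas]) (kL = 0.150 min⁻¹)
    starting material + dissolved gas + catalyst → catalyst + target (k = 0.0190 M⁻² min⁻¹)

Target plus isomer comes to 51.5 % in Wednesday's flask and 64.7 % in Sunday's. Sunday's flask ends at 52.4 % target against 46.5 % at Wednesday's shorter time, and that gap comes from the difference in time. Taking the quench step away from Sunday's flask gives 70.2 % target, so the quench is part of what holds it at 52.4 %. The corrected constant leaves 24.3 % of the starting material at the end of Wednesday's flask, which holds 24.9 %. For a reading of Sunday's flask at 30 h, the same constant leaves 49.3 %, and that flask holds 49.3 %.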